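The data were computed from invented constants.

The vessel, closed, fed or flowing, is what differs between the set-ups below, and the number to watch in each is the ratio c(over-reaction product)/c(target).

| flask | electrophile | nucleophile | free base | protic impurity | remark | time |
|---|---|---|---|---|---|---|
| cedar | 0.50 M | 0.40 M | 0.50 M | 0.10 M | run made earlier |  |
| elm | 0.50 M | 0.56 M | 0.50 M | 0.10 M | run made earlier |  |
| alder | 0.50 M | 0.88 M | 0.50 M | 0.10 M | run made earlier |  |
| red | 0.50 M | 0.400 M | 0.500 M | 0.100 M | one stirred flow tank at steady state, fed with the mixture as stated, mean residence time 5.0 h |  |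
| ochre | 0.50 M (fed, over 2.50 h) | 0.400 M | 0.500 M | 0.100 M | all but electrophile at the start; electrophile goes in evenly over 2.50 h, the run ends at 5.0 h | 5.0 h |
| teal | 0.50 M | 0.400 M | 0.500 M | 0.100 M | a single well-mixed tank run continuously and read at steady state, 25.0 h in it on average |  |
| violet | 0.50 M | 0.400 M | 0.500 M | 0.100 M | a closed flask charged with all of it at once and left for 5.0 h | 5.0 h |

- cedar (time / h: target / %, over-reaction product / %): 0.250: 0.9, 0; 0.417: 4.8, 0; 0.667: 4.4, 0; 1.00: 6.8, 2.1; 2.00: 12.1, 0; 3.00: 13.2, 0.2
- elm (time / h: target / %, over-reaction product / %): 0.250: 3.5, 0; 0.833: 8.3, 2.7; 1.33: 12.5, 0; 2.00: 15.5, 0.5; 3.00: 20.1, 3.9; 4.00: 22.7, 3.0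
- alder (time / h: target / %, over-reaction product / %): 0.667: 10.1, 0; 1.33: 16.8, 0.2; 2.00: 24.2, 2.8; 2.50: 26.2, 3.4; 3.00: 30.1, 3.7; 4.00: 31.8, 5.1

(each reading ± 1 percentage point)

- the stated concentrations are those of everything mixed, before any reaction; amounts are the same in each set-up
- the feed brings no volume worth counting
- the earlier runs were made in a closed, stirred flask

* the set-up with the highest share of target in all that became target or over-reaction product, at the outlet or at the end ("none" if the first two lie within 2 percentage points) (red / ochre / teal / violet / none)
* share of target in all that became target or over-reaction product, at the outlet or at the end, red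
* share of target in all that became target or over-reaction product, at the outlet or at the end, ochre
* share of target in all that became target or over-reaction product, at the outlet or at the end, teal
* share of target in all that became target or over-reaction product, at the outlet or at the end, violet

The reckoning here runs from the fastest rung to the slowest.

1. Feed. Ochre's electrophile goes in over 2.50 h, so it arrives on average at 1.25 h.

2. Age. Taken as formed evenly, violet's target is on average 2.50 h old at the end, half of its 5.0 h window. Ochre's window opens later, at the mean arrival, so its target is on average 1.88 h old. Even formation is a rough assumption.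

3. Ageing. At 4.00 h, the ratio reads 0.132 in elm and 0.160 in alder, with a scatter of 1 percentage point on each reading, although they hold 0.56 M and 0.88 M of nucleophile. Taken as first-order ageing of target, the pooled readings give the ageing constant kO = 0.0743 h⁻¹, an ageing time of 13.5 h.

4. Closed flasks. The run time of 5.0 h is shorter than the ageing time. The selectivity to target is then reckoned as about 1/(1 + kO·age): 84.3% for violet and 87.8% for ochre. Ochre leads by 3.5 points, more than the margin.

5. Tanks. At steady state, over-reaction product leaves at c(over-reaction product)/τ and forms at kO·c(target), so the average age of target in the reckoning is τ. Red, at 5.0 h, gives 72.9%. Teal, at 25.0 h, longer than the ageing time, gives 35.0%.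

The forecast differs, with 77% for red, 83% for ochre, 70% for teal, 84% for violet and best none, since “The top two are within 2 points”.

The flasks give 74.5% for red, 86.0% for ochre, 36.9% for teal and 82.1% for violet, and best is ochre.

    electrophile + nucleophile → acid set free + target (k = 8.60 × 10⁻⁵ M⁻¹ s⁻¹)
    nucleophile + acid set free ⇌ protonated nucleophile, settled at all times (K = 46.0 M⁻¹)
    acid set free + free base ⇌ salt of the base (K = 3.30 M⁻¹, k = 0.00440 M⁻¹ s⁻¹)
    electrophile ⇌ dormant form (K = 0.670, k = 7.30 × 10⁻⁴ s⁻¹)
    protic impurity + free base → quenched reagent (k = 3.80 × 10⁻⁴ M⁻¹ s⁻¹)
    target → over-reaction product (k = 1.90 × 10⁻⁵ s⁻¹)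

In ochre, the feed ended at 2.50 h with target at 7.90% and over-reaction product at 0.499%; by 5.00 h they stood at 16.4% and 2.68%, with electrophile still at 48.2%. The midpoint of ochre's target-forming turnover came at 2.71 h, an age near 2.29 h, and kO then gives 85.5% against the flask's 86.0%. Ochre read at 3.0 h has a reckoned age of 0.875 h, so kO gives 93.9%, and that flask holds 92.6%.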